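**Retrosynthetic overview**

1. The target is cut at six like bonds, one per ring. On each of the two 4,4-dimethylcyclohexadienone caps and each of the four phloroglucinol rings, the butyryl C=O sits on the only ring carbon that is neither a CH2-bridge carbon nor the CMe2 carbon, between two oxygen-bearing ring carbons. Cutting all six ring C–C(=O) bonds gives the acyl-free hexamer and butyric anhydride.
2. The acyl-free hexamer comes from a hexabenzyl ester in which every future acyl carbon is blocked as CO2Bn. Hydrogenolysis and gentle heat remove the blocks as toluene and CO2; benzyl is chosen because saponifying simple alkyl esters in hot alkali would scramble the methylene bridges.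
3. The hexaester is cut at its central CH2 (formaldehyde) into two identical cap–CH2–ring–CH2–ring trimers. Each trimer is grown from the cap by two rounds of Mannich-base formation and quinone-methide coupling with benzyl 2,4,6-trihydroxybenzoate.
4. The cap is the C,C-dimethylated form of that same benzyl ester, which is made from 2,4,6-trihydroxybenzoic acid. No ring is constructed at any stage: all six carbocycles are the purchased benzene ring, two of them dearomatised by the gem-dimethylation.

Key step: step 9

Assumption: the target is one drawn tautomer of a mobile set of enolised β-triketone forms and has no stereocentre; every compound below is written in the tautomer that matches the target SMILES.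

**Route**

Step 1
Reactants: 1 2,4,6-trihydroxybenzoic acid; 2 benzyl bromide
Product: 3 benzyl 2,4,6-trihydroxybenzoate
Conditions: BnBr (1.05 equiv), KHCO3 (1.1 equiv), DMF, rt
Reagents that add atoms: benzyl bromide, BrCc1ccccc1
Why: Bicarbonate ionises only the strongly acidic carboxyl group while the hydrogen-bonded phenols stay protonated, so SN2 O-alkylation of the carboxylate (esterification by carboxylate alkylation) should give the benzyl ester at a temperature too low for decarboxylation.

Step 2
Reactants: 3 benzyl 2,4,6-trihydroxybenzoate; 4 methyl iodide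
Product: 5 benzyl 2,4-dihydroxy-3,3-dimethyl-6-oxocyclohexa-1,4-diene-1-carboxylate (cap ester)
Conditions: MeI (2.2 equiv), BnONa (3 equiv), BnOH, 0 °C to rt; then aq. HCl
Reagents that add atoms: methyl iodide, CI
Why: Twofold C-methylation of the phloroglucinol anion in a protic medium (the classical conversion of 2-acylphloroglucinols into acylfilicinic acids) should put both methyl groups on one free ring carbon, because the once-methylated carbon is the most electron-rich site of the re-formed anion, and benzyloxide in benzyl alcohol makes any ester exchange degenerate.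

Step 3
Reactants: 5 cap ester; 6 N,N-dimethylmethyleneiminium iodide (Eschenmoser's salt)
Product: 7 benzyl 5-[(dimethylamino)methyl]-2,4-dihydroxy-3,3-dimethyl-6-oxocyclohexa-1,4-diene-1-carboxylate (cap Mannich base)
Conditions: CH2=NMe2+ I− (1.3 equiv), K2CO3 (0.5 equiv), MeCN, 0 °C to rt, 5 added slowly to the salt
Reagents that add atoms: Eschenmoser's salt, C=[N+](C)C.[I-]
Why: Mannich aminomethylation by the preformed iminium ion at the only enolic CH of the vinylogous acid, with inverse addition keeping the Mannich base from alkylating unreacted 5.

Step 4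
Reactants: 7 cap Mannich base; 3 benzyl 2,4,6-trihydroxybenzoate (4 equiv)
Product: 9 benzyl 3-{[5-(benzyloxycarbonyl)-2,4-dihydroxy-3,3-dimethyl-6-oxocyclohexa-1,4-dien-1-yl]methyl}-2,4,6-trihydroxybenzoate (cap–ring dimer), via methylidene trione 8 (not isolated)
Conditions: 1,4-dioxane, 80 °C, N2 sweep
Reagents that add atoms: none
Why: On heating the betaine loses dimethylamine (E1cB retro-Mannich elimination) to a 2-methylidene-1,3-dione, an ortho-quinone-methide equivalent, which a free ring carbon of 3 should capture by conjugate addition (Michael-type Friedel–Crafts alkylation), the excess of 3 keeping the product's remaining free carbon from competing.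

Step 5
Reactants: 9 cap–ring dimer; 6 Eschenmoser's salt
Product: 10 benzyl 3-{[5-(benzyloxycarbonyl)-2,4-dihydroxy-3,3-dimethyl-6-oxocyclohexa-1,4-dien-1-yl]methyl}-5-[(dimethylamino)methyl]-2,4,6-trihydroxybenzoate (dimer Mannich base)
Conditions: CH2=NMe2+ I− (1.2 equiv), K2CO3 (0.5 equiv), MeCN, rt
Reagents that add atoms: Eschenmoser's salt, C=[N+](C)C.[I-]
Why: Mannich reaction at the single remaining ring CH of 9, the phloroglucinol carbon flanked by two hydroxyl groups, the cap ring having no free carbon left.

Step 6
Reactants: 10 dimer Mannich base; 3 benzyl 2,4,6-trihydroxybenzoate (4 equiv)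
Product: 12 cap–ring–ring trimer tribenzyl ester (dimer 9 carrying at C-5 of its benzoate ring a CH2 link to C-3 of a further benzyl 2,4,6-trihydroxybenzoate unit), via dimer quinone methide 11 (not isolated)
Conditions: 1,4-dioxane, 100 °C, N2 sweep
Reagents that add atoms: none
Why: Thermal loss of dimethylamine from the phenolic Mannich base gives an ortho-quinone methide that a free carbon of 3 should trap by conjugate addition (quinone-methide alkylation of a phloroglucinol), again with excess 3 so that the trimer keeps one free ring carbon.

Step 7
Reactants: 12 trimer tribenzyl ester (2 equiv); 13 formaldehyde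
Product: 15 hexamer hexabenzyl ester (two molecules of 12 joined by one CH2 between the free ring carbons of their terminal benzoate rings), via hydroxymethyl trimer 14 (not isolated)
Conditions: 37% aq. CH2O (0.5 equiv), Et3N (cat.), THF–EtOH, rt to 40 °C
Reagents that add atoms: formaldehyde, C=O
Why: Lederer–Manasse hydroxymethylation at the one free ring carbon, dehydration to a quinone methide and capture by a second trimer (the classical formaldehyde methylene-bis condensation of acylphloroglucinols) can give only the symmetrical hexamer, because each trimer has a single nucleophilic carbon.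

Step 8
Reactants: 15 hexamer hexabenzyl ester
Product: 17 acyl-free hexamer (linear filicinic acid–CH2–[phloroglucinol–CH2]4–filicinic acid with one free CH on every ring), via hexamer hexacarboxylic acid 16 (not isolated)
Conditions: H2 (1 atm), 10% Pd/C, THF–MeOH, rt; filter under Ar; then 55 °C, Ar
Reagents that add atoms: none
Why: Hydrogenolysis of the six benzyl esters at neutral pH frees 2,4,6-trihydroxybenzoic and vinylogous β-keto acids that should lose CO2 on gentle warming through their keto tautomers (thermal decarboxylation), while the diarylmethane bridges and the enolised trione double bonds are not reduced at one atmosphere and no alkali is present to scramble the bridges.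

Step 9
Reactants: 17 acyl-free hexamer; 18 butyric anhydride
Product: 19 target CNP0237140.0 (hexabutyryl hexamer)
Conditions: (PrCO)2O (7 equiv), BF3·OEt2 (excess), 1,4-dioxane, 10 to 40 °C, Ar; then aq. NaOAc, MeOH, rt
Reagents that add atoms: butyric anhydride, CCCC(=O)OC(=O)CCC
Why: Proposed new method: BF3 activates butyric anhydride to an acylium-like complex, and each ring is attacked at its one unsubstituted carbon, the nucleophilic terminus of a phloroglucinol or of an enolised 1,3,5-trione lying between two oxygen-bearing carbons; where oxygen is acylated first, the same Lewis acid moves the acyl group to that carbon by a Fries shift. The closest known reactions are the BF3-mediated C-acylation of phloroglucinol and of filicinic acid with anhydrides and the O-to-C acyl migration of 1,3-dione enol esters; what is new is running it six times on one molecule that carries five acid-labile diarylmethane-type bridges. No ring is closed and no stereocentre is formed. Two selectivities are needed: carbon over oxygen acylation, and acylation faster than retro-Friedel–Crafts bridge cleavage or xanthene-forming dehydration between neighbouring phenols. The first rests on the single open carbon per ring and on the boron-bound, hydrogen-bonded ortho-hydroxy ketone being the thermodynamic sink; the second rests on the mild boron Lewis acid, the low temperature and the fact that every installed ketone deactivates its ring towards protonation at the bridge carbons. The same deactivation stops each ring at one acyl group, so the count ends at six.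

**Compound list**

1 | 2,4,6-trihydroxybenzoic acid | OC(=O)c1c(O)cc(O)cc1O | starting material
2 | benzyl bromide | BrCc1ccccc1 | starting material
3 | benzyl 2,4,6-trihydroxybenzoate | O=C(OCc1ccccc1)c1c(O)cc(O)cc1O | intermediate
4 | methyl iodide | CI | starting material
5 | benzyl 2,4-dihydroxy-3,3-dimethyl-6-oxocyclohexa-1,4-diene-1-carboxylate (cap ester) | O=C(OCc1ccccc1)C1=C(O)C(C)(C)C(O)=CC1=O | intermediate
6 | N,N-dimethylmethyleneiminium iodide (Eschenmoser's salt) | C=[N+](C)C.[I-] | starting material
7 | benzyl 5-[(dimethylamino)methyl]-2,4-dihydroxy-3,3-dimethyl-6-oxocyclohexa-1,4-diene-1-carboxylate (cap Mannich base) | CN(C)CC1=C(O)C(C)(C)C(O)=C(C(=O)OCc2ccccc2)C1=O | intermediate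
8 | benzyl 2-hydroxy-3,3-dimethyl-5-methylidene-4,6-dioxocyclohex-1-ene-1-carboxylate (methylidene trione) | C=C1C(=O)C(C)(C)C(O)=C(C(=O)OCc2ccccc2)C1=O | intermediate
9 | benzyl 3-{[5-(benzyloxycarbonyl)-2,4-dihydroxy-3,3-dimethyl-6-oxocyclohexa-1,4-dien-1-yl]methyl}-2,4,6-trihydroxybenzoate (cap–ring dimer) | O=C(OCc1ccccc1)C1=C(O)C(C)(C)C(O)=C(Cc2c(O)cc(O)c(C(=O)OCc3ccccc3)c2O)C1=O | intermediate
10 | benzyl 3-{[5-(benzyloxycarbonyl)-2,4-dihydroxy-3,3-dimethyl-6-oxocyclohexa-1,4-dien-1-yl]methyl}-5-[(dimethylamino)methyl]-2,4,6-trihydroxybenzoate (dimer Mannich base) | O=C(OCc1ccccc1)C1=C(O)C(C)(C)C(O)=C(Cc2c(O)c(CN(C)C)c(O)c(C(=O)OCc3ccccc3)c2O)C1=O | intermediate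
11 | dimer quinone methide (ortho-quinone methide formed from 10 by loss of dimethylamine) | C=C1C(=O)C(C(=O)OCc2ccccc2)=C(O)C(CC3=C(O)C(C)(C)C(O)=C(C(=O)OCc4ccccc4)C3=O)=C1O | intermediate
12 | cap–ring–ring trimer tribenzyl ester | O=C(OCc1ccccc1)C1=C(O)C(C)(C)C(O)=C(Cc2c(O)c(Cc3c(O)cc(O)c(C(=O)OCc4ccccc4)c3O)c(O)c(C(=O)OCc3ccccc3)c2O)C1=O | intermediate
13 | formaldehyde | C=O | starting material
14 | hydroxymethyl trimer (12 with CH2OH on its free ring carbon) | O=C(OCc1ccccc1)C1=C(O)C(C)(C)C(O)=C(Cc2c(O)c(Cc3c(O)c(CO)c(O)c(C(=O)OCc4ccccc4)c3O)c(O)c(C(=O)OCc3ccccc3)c2O)C1=O | intermediate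
15 | hexamer hexabenzyl ester | O=C(OCc7ccccc7)C1=C(O)C(C)(C)C(O)=C(Cc2c(O)c(Cc3c(O)c(Cc4c(O)c(Cc5c(O)c(CC6=C(O)C(C)(C)C(O)=C(C(=O)OCc7ccccc7)C6=O)c(O)c(C(=O)OCc6ccccc6)c5O)c(O)c(C(=O)OCc5ccccc5)c4O)c(O)c(C(=O)OCc4ccccc4)c3O)c(O)c(C(=O)OCc3ccccc3)c2O)C1=O | intermediate
16 | hexamer hexacarboxylic acid | OC(=O)C1=C(O)C(C)(C)C(O)=C(Cc2c(O)c(Cc3c(O)c(Cc4c(O)c(Cc5c(O)c(CC6=C(O)C(C)(C)C(O)=C(C(=O)O)C6=O)c(O)c(C(=O)O)c5O)c(O)c(C(=O)O)c4O)c(O)c(C(=O)O)c3O)c(O)c(C(=O)O)c2O)C1=O | intermediate
17 | acyl-free hexamer (two filicinic acid caps, four phloroglucinol rings, five CH2 bridges) | OC1=CC(=O)C(Cc2c(O)c(Cc3c(O)c(Cc4c(O)c(Cc5c(O)c(CC6=C(O)C(C)(C)C(O)=CC6=O)c(O)cc5O)c(O)cc4O)c(O)cc3O)c(O)cc2O)=C(O)C1(C)C | intermediate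
18 | butyric anhydride | CCCC(=O)OC(=O)CCC | starting material
19 | target CNP0237140.0 | CCCC(=O)C1=C(O)C(C)(C)C(O)=C(Cc2c(O)c(Cc3c(O)c(Cc4c(O)c(Cc5c(O)c(CC6=C(O)C(C)(C)C(O)=C(C(=O)CCC)C6=O)c(O)c(C(=O)CCC)c5O)c(O)c(C(=O)CCC)c4O)c(O)c(C(=O)CCC)c3O)c(O)c(C(=O)CCC)c2O)C1=O | target

**Step count**

Total steps: 9. Longest linear sequence: 9 (steps 1 to 9; compound 3 from step 1 re-enters at steps 4 and 6).

**Steps most likely to fail**

Step 9 (proposed new method). The Lewis acid may cleave and re-form the methylene bridges, giving shorter and longer oligomers. It may also dehydrate neighbouring phenols to xanthenes, stop at partly acylated mixtures, or leave acyl groups on oxygen. The fallback uses only known chemistry and puts the acyl groups in before the bridges. It sets out from butyric anhydride 18, with purchased phloroglucinol (Oc1cc(O)cc(O)c1) as the ring source, and comes back to the route at the target 19. Phloroglucinol is C-acylated with 18 and BF3·OEt2 to 1-(2,4,6-trihydroxyphenyl)butan-1-one F1. Part of F1 is gem-dimethylated with methyl iodide 4 (NaOMe, MeOH) to butyrylfilicinic acid F2. Aminomethylation of F2 with Eschenmoser's salt 6 gives the cap Mannich base F3, which is heated with excess F1 in dioxane to give the butyryl cap–ring dimer F4. A second aminomethylation with 6 gives the dimer Mannich base F5, and heating F5 with excess F1 gives the butyryl trimer F6. Two molecules of F6 are joined with formaldehyde 13 (0.5 equiv, conditions of step 7) to give 19 directly. Every bridge is then formed on rings already deactivated by their chelated ketones, which is the classical way methylene-linked acylphloroglucinols are assembled.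

Step 8. Hydrogenolysis may stall through fouling of the catalyst by the polyphenol, the enolised trione rings may be partly saturated, CO2 loss may be incomplete, and the electron-rich product may oxidise in air. The fallback is palladium-free and non-reductive; it sets out from 15 and comes back at 16. Compound 15 is heated with LiI in EtOAc, where iodide removes the benzyl groups by SN2 attack at the benzylic carbon. Acidification with aqueous citric acid gives the hexacarboxylic acid 16, which is warmed under argon as in the second half of step 8 to give 17. No hydrogen, no catalyst and no strong acid or base are involved.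

Step 6. The bifunctional monomer 3 may be alkylated at both free carbons, and the liberated amine may promote exchange of methylene bridges, so that branched or over-long oligomers form beside the trimer. The fallback changes the order of assembly; it sets out from the dimer Mannich base 10, comes back at 15, and replaces steps 6 and 7. Benzyl ester 3 (large excess) is condensed with formaldehyde 13 under the conditions of step 7 to give the central dimer dibenzyl 3,3'-methylenebis(2,4,6-trihydroxybenzoate) F7. Compound F7 is then heated in dioxane with two equivalents of 10. Each ring of F7 has exactly one free carbon, so the two quinone-methide alkylations can only give the linear hexaester 15 and no over-alkylation is possible in the fragment union.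

**Further compounds**

F1 | step 9 | 1-(2,4,6-trihydroxyphenyl)butan-1-one | CCCC(=O)c1c(O)cc(O)cc1O
F2 | step 9 | butyrylfilicinic acid (2-butanoyl-3,5-dihydroxy-4,4-dimethylcyclohexa-2,5-dien-1-one) | CCCC(=O)C1=C(O)C(C)(C)C(O)=CC1=O
F3 | step 9 | cap Mannich base (2-butanoyl-6-[(dimethylamino)methyl]-3,5-dihydroxy-4,4-dimethylcyclohexa-2,5-dien-1-one) | CCCC(=O)C1=C(O)C(C)(C)C(O)=C(CN(C)C)C1=O
F4 | step 9 | butyryl cap–ring dimer (butyrylfilicinic acid linked by CH2 to C-3 of 1-(2,4,6-trihydroxyphenyl)butan-1-one) | CCCC(=O)C1=C(O)C(C)(C)C(O)=C(Cc2c(O)cc(O)c(C(=O)CCC)c2O)C1=O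
F5 | step 9 | dimer Mannich base (F4 with CH2NMe2 on its free aromatic carbon) | CCCC(=O)C1=C(O)C(C)(C)C(O)=C(Cc2c(O)c(CN(C)C)c(O)c(C(=O)CCC)c2O)C1=O
F6 | step 9 | butyryl trimer (cap–CH2–ring–CH2–ring with one free aromatic carbon) | CCCC(=O)C1=C(O)C(C)(C)C(O)=C(Cc2c(O)c(Cc3c(O)cc(O)c(C(=O)CCC)c3O)c(O)c(C(=O)CCC)c2O)C1=O
F0 | step 8 | none | none
F7 | step 6 | dibenzyl 3,3'-methylenebis(2,4,6-trihydroxybenzoate) | O=C(OCc1ccccc1)c1c(O)cc(O)c(Cc2c(O)cc(O)c(C(=O)OCc3ccccc3)c2O)c1O
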